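## Retrosynthetic overview

- The last bonds made are C6–CH2 (B-alkyl Suzuki coupling with hydroborated 2-methylbut-3-en-2-ol) and C3–C1' (site-selective Suzuki coupling of 3,6-diiodochromone 17 with chromenyl boronate 12); a global fluoride desilylation ends the route.
- The pyran ring on ring B is cut at C4''–C5' and at C3''–C2'' (pyran atoms O1'', C2''(Me2), C3'', C4''). This leads back to aryl isopropenyl ether 6 and the acetaldehyde enol silane 7, joined by a cationic formal [4+2] annulation–dehydration of the oxa-Povarov type.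
- Enabling feature: the ether oxygen O1'' on C4' of ring B, its ortho carbon C5' and the acetone-derived carbon C2'' form a 2-oxadiene once C2'' is an oxocarbenium centre (C5'=C4'–O1''(+)=C2''). The 2',4'-dioxygenation of ring B makes C5' (para to O2') the nucleophilic terminus, while C3' is shielded between two oxygens.
- Ring order: ring B is bought; the pyran ring is built on it (step 5); ring C of the chromone is closed onto ring A by iodocyclisation of a symmetrical enaminone (step 9); the halves are then joined.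

Key step: step 5

Remark: the target has no stereocentre; the only stereocentre of the route (C4 of chromanol 10) is transient and racemic. The aryl isopropenyl ethers 4–6 are acid-labile and are to be handled under neutral or basic conditions.

## Route

Step 1
Reactants: 1 resorcinol monobenzoate (3-hydroxyphenyl benzoate)
Product: 2 2-bromo-5-hydroxyphenyl benzoate
Conditions: NBS (1.0 equiv), MeCN, −10 °C → rt
Reagents that add atoms: N-bromosuccinimide, O=C1CCC(=O)N1Br
Why: Electrophilic aromatic bromination should go para to the free hydroxyl, the far stronger donor than the benzoyloxy group, which places bromine ortho to the acylated oxygen.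

Step 2
Reactants: 2 2-bromo-5-hydroxyphenyl benzoate; 3 potassium trifluoro(prop-1-en-2-yl)borate
Product: 4 2-bromo-5-(prop-1-en-2-yloxy)phenyl benzoate
Conditions: Cu(OAc)2 (20 mol %), pyridine (3 equiv), 4 Å MS, CH2Cl2, O2 (1 atm), rt
Reagents that add atoms: none
Why: Chan–Lam–Evans oxidative C–O coupling of a phenol with an alkenyltrifluoroborate under divalent copper and O2 should give the aryl alkenyl ether at room temperature without touching the aryl bromide or the benzoate.

Step 3
Reactants: 4 2-bromo-5-(prop-1-en-2-yloxy)phenyl benzoate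
Product: 5 2-bromo-5-(prop-1-en-2-yloxy)phenol
Conditions: K2CO3 (20 mol %), MeOH, 0 °C → rt; pH 7 buffer work-up
Reagents that add atoms: none
Why: Base-catalysed transesterification (methanolysis) of the aryl benzoate should free the phenol, and the enol ether is stable to base.

Step 4
Reactants: 5 2-bromo-5-(prop-1-en-2-yloxy)phenol
Product: 6 [2-bromo-5-(prop-1-en-2-yloxy)phenoxy]tri(propan-2-yl)silane
Conditions: TIPSCl (1.2 equiv), imidazole (2.5 equiv), DMF, rt
Reagents that add atoms: chlorotri(propan-2-yl)silane, CC(C)[Si](Cl)(C(C)C)C(C)C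
Why: Standard phenol silylation should give the TIPS ether, which turns the ring into an electron-rich resorcinol diether and shields the carbon between the two oxygens.

Step 5
Reactants: 6 [2-bromo-5-(prop-1-en-2-yloxy)phenoxy]tri(propan-2-yl)silane; 7 (ethenyloxy)trimethylsilane
Product: 11 6-bromo-2,2-dimethyl-7-[tri(propan-2-yl)silyloxy]-2H-chromene, via alpha-chloro ether 8 (not isolated), via beta-aryloxy aldehyde 9 (not isolated), via racemic chroman-4-ol 10 (not isolated)
Conditions: HCl (1.0 equiv, 4 M in dioxane), CH2Cl2, −78 °C, 15 min; then 7 (1.5 equiv), Me3SiOTf (20 mol %), −78 → 0 °C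
Reagents that add atoms: none
Why: Proposed new method: Markovnikov addition of HCl to the isopropenyl ether should give the tertiary alpha-chloro ether 8, whose only leaving group is chloride, so Me3SiOTf can ionise it in one sense only, to the O-aryl oxocarbenium ion in which C5 and C4 of the arene, the ether oxygen and the CMe2 carbon form a cationic 2-oxadiene. The enol silane 7 should attack the CMe2 carbon through its CH2 terminus (Mukaiyama-type addition, forming the C2–C3 bond of the pyran and releasing Me3SiCl) to give aldehyde 9; the silyl-activated aldehyde then alkylates arene carbon C5 of 6 (the later C4a) in a 6-exo-trig Friedel–Crafts hydroxyalkylation (forming the C4–C4a bond) to give chromanol 10, whose benzylic C–O bond, flanked by an ortho and a para oxygen donor, ionises under the same acid and loses the C3 proton (E1) to give the 2H-chromene. The closest known reaction types are the oxa-Povarov reaction (formal [4+2] cycloaddition of aldehyde-derived O-aryl oxocarbenium ions with alkenes to give chromans), Lewis-acid couplings of alpha-halo ethers and ketals with silyl enol ethers, and the acid-mediated cyclodehydration of 3-aryloxypropanals to 2H-chromenes; new here is their merger on a ketone-derived O-aryl oxocarbenium ion with an acetaldehyde enol silane as a two-carbon acetylene equivalent. The pyran ring is the only ring closed, stepwise and in the order C2–C3 then C4–C4a, and the C4 carbinol stereocentre of 10 forms as a racemate and is destroyed in the same flask, so no stereocontrol is needed. The step needs site selectivity between the two arene carbons ortho to the ether oxygen, and the substrate secures it: C5 is para to the silyloxy donor and unhindered, whereas C3 lies between two oxygens, one carrying the bulky TIPS group. It also needs C–C bond formation to outrun proton loss from the oxocarbenium ion, which the low temperature and the high nucleophilicity of the enol silane should secure.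

Step 6
Reactants: 11 6-bromo-2,2-dimethyl-7-[tri(propan-2-yl)silyloxy]-2H-chromene
Product: 12 2-{2,2-dimethyl-7-[tri(propan-2-yl)silyloxy]-2H-chromen-6-yl}-4,4,5,5-tetramethyl-1,3,2-dioxaborolane
Conditions: B2pin2 (1.3 equiv), Pd(dppf)Cl2 (5 mol %), KOAc (3 equiv), 1,4-dioxane, 90 °C
Reagents that add atoms: bis(pinacolato)diboron, CC1(C)OB(OC1(C)C)B1OC(C)(C)C(C)(C)O1
Why: Miyaura borylation of the aryl bromide under weak-base conditions should give the pinacol boronate and leave the chromene double bond and the silyl ether intact.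

Step 7
Reactants: 13 1-(2,4,6-trihydroxyphenyl)ethan-1-one
Product: 14 1-(2,6-dihydroxy-4-{[2-(trimethylsilyl)ethoxy]methoxy}phenyl)ethan-1-one
Conditions: SEMCl (1.05 equiv), i-Pr2NEt (1.2 equiv), CH2Cl2–THF, 0 °C
Reagents that add atoms: 2-(trimethylsilyl)ethoxymethyl chloride, C[Si](C)(C)CCOCCl
Why: O-Alkylation should occur at the 4-hydroxyl, the most acidic and the only one not hydrogen-bonded to the ketone, which keeps the molecule symmetrical.

Step 8
Reactants: 14 1-(2,6-dihydroxy-4-{[2-(trimethylsilyl)ethoxy]methoxy}phenyl)ethan-1-one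
Product: 15 (E)-1-(2,6-dihydroxy-4-{[2-(trimethylsilyl)ethoxy]methoxy}phenyl)-3-(dimethylamino)prop-2-en-1-one
Conditions: DMF dimethyl acetal (3 equiv), toluene, 90 °C
Reagents that add atoms: N,N-dimethylformamide dimethyl acetal, COC(OC)N(C)C
Why: Condensation of the methyl ketone with the amide acetal should give the E-enaminone, the chelated ortho hydroxyls being poor partners for O-methylation.

Step 9
Reactants: 15 (E)-1-(2,6-dihydroxy-4-{[2-(trimethylsilyl)ethoxy]methoxy}phenyl)-3-(dimethylamino)prop-2-en-1-one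
Product: 16 5-hydroxy-3-iodo-7-{[2-(trimethylsilyl)ethoxy]methoxy}-4H-chromen-4-one
Conditions: I2 (1.1 equiv), CHCl3, rt
Reagents that add atoms: iodine, II
Why: Gammill iodocyclisation (iodination of the enaminone alpha-carbon, conjugate addition of an ortho hydroxyl, loss of dimethylamine) should give one 3-iodochromone because the two ortho hydroxyls are equivalent.

Step 10
Reactants: 16 5-hydroxy-3-iodo-7-{[2-(trimethylsilyl)ethoxy]methoxy}-4H-chromen-4-one
Product: 17 5-hydroxy-3,6-diiodo-7-{[2-(trimethylsilyl)ethoxy]methoxy}-4H-chromen-4-one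
Conditions: BnMe3N ICl2 (1.05 equiv), CaCO3, CH2Cl2–MeOH, rt
Reagents that add atoms: benzyltrimethylammonium dichloroiodate, C[N+](C)(C)Cc1ccccc1.Cl[I-]Cl
Why: Electrophilic iodination should go ortho to the free 5-hydroxyl, at C6, as in the 6-iodination of 5-hydroxy-7-alkoxyflavones, with CaCO3 buffering the HCl so that the SEM acetal survives.

Step 11
Reactants: 17 5-hydroxy-3,6-diiodo-7-{[2-(trimethylsilyl)ethoxy]methoxy}-4H-chromen-4-one; 12 2-{2,2-dimethyl-7-[tri(propan-2-yl)silyloxy]-2H-chromen-6-yl}-4,4,5,5-tetramethyl-1,3,2-dioxaborolane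
Product: 18 3-{2,2-dimethyl-7-[tri(propan-2-yl)silyloxy]-2H-chromen-6-yl}-5-hydroxy-6-iodo-7-{[2-(trimethylsilyl)ethoxy]methoxy}-4H-chromen-4-one
Conditions: 12 (1.05 equiv), Pd(OAc)2 (5 mol %), SPhos (10 mol %), K3PO4 (3 equiv), THF–H2O, 40 °C
Reagents that add atoms: none
Why: Suzuki–Miyaura coupling should be site-selective because zerovalent palladium inserts far faster into the alpha-iodoenone C3–I bond than into the C6–I bond, which is flanked by a phenoxide and an alkoxy group on an electron-rich ring.

Step 12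
Reactants: 18 3-{2,2-dimethyl-7-[tri(propan-2-yl)silyloxy]-2H-chromen-6-yl}-5-hydroxy-6-iodo-7-{[2-(trimethylsilyl)ethoxy]methoxy}-4H-chromen-4-one; 19 2-methylbut-3-en-2-ol
Product: 21 3-{2,2-dimethyl-7-[tri(propan-2-yl)silyloxy]-2H-chromen-6-yl}-5-hydroxy-6-(3-hydroxy-3-methylbutyl)-7-{[2-(trimethylsilyl)ethoxy]methoxy}-4H-chromen-4-one, via alkylborane 20 (not isolated)
Conditions: 19 (3 equiv), 9-BBN-H (6.3 equiv), THF, 0 °C → rt; then 18, Pd(dppf)Cl2 (10 mol %), K3PO4 (3 M aq), DMF, 60 °C
Reagents that add atoms: none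
Why: Anti-Markovnikov hydroboration of the terminal alkene (the first equivalent of borane being taken up by the hydroxyl) followed by B-alkyl Suzuki–Miyaura coupling should install the saturated hydroxyalkyl chain directly, so that no hydrogenation ever meets the chromene double bond.

Step 13
Reactants: 21 3-{2,2-dimethyl-7-[tri(propan-2-yl)silyloxy]-2H-chromen-6-yl}-5-hydroxy-6-(3-hydroxy-3-methylbutyl)-7-{[2-(trimethylsilyl)ethoxy]methoxy}-4H-chromen-4-one
Product: 23 5,7-dihydroxy-6-(3-hydroxy-3-methylbutyl)-3-(7-hydroxy-2,2-dimethyl-2H-chromen-6-yl)-4H-chromen-4-one (target), via 7-O-SEM phenol 22 (not isolated)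
Conditions: Bu4NF (6 equiv), THF–DMPU, 0 °C → 50 °C
Reagents that add atoms: none
Why: Fluoride should first cleave the aryl TIPS ether and then the SEM ether by attack at silicon with loss of ethene and formaldehyde, helped by the acidic 7-hydroxychromone leaving group, under non-acidic conditions that spare the tertiary alcohol and the chromene.

## Compound list

1 | resorcinol monobenzoate (3-hydroxyphenyl benzoate) | O=C(Oc1cccc(O)c1)c1ccccc1 | starting material
2 | 2-bromo-5-hydroxyphenyl benzoate | O=C(Oc1cc(O)ccc1Br)c1ccccc1 | intermediate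
3 | potassium trifluoro(prop-1-en-2-yl)borate | [K+].C=C(C)[B-](F)(F)F | starting material
4 | 2-bromo-5-(prop-1-en-2-yloxy)phenyl benzoate | C=C(C)Oc1ccc(Br)c(OC(=O)c2ccccc2)c1 | intermediate
5 | 2-bromo-5-(prop-1-en-2-yloxy)phenol | C=C(C)Oc1ccc(Br)c(O)c1 | intermediate
6 | [2-bromo-5-(prop-1-en-2-yloxy)phenoxy]tri(propan-2-yl)silane | C=C(C)Oc1ccc(Br)c(O[Si](C(C)C)(C(C)C)C(C)C)c1 | intermediate
7 | (ethenyloxy)trimethylsilane | C=CO[Si](C)(C)C | starting material
8 | [2-bromo-5-(2-chloropropan-2-yloxy)phenoxy]tri(propan-2-yl)silane (not isolated) | CC(C)(Cl)Oc1ccc(Br)c(O[Si](C(C)C)(C(C)C)C(C)C)c1 | intermediate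
9 | 3-{4-bromo-3-[tri(propan-2-yl)silyloxy]phenoxy}-3-methylbutanal (not isolated) | CC(C)(CC=O)Oc1ccc(Br)c(O[Si](C(C)C)(C(C)C)C(C)C)c1 | intermediate
10 | racemic 6-bromo-2,2-dimethyl-7-[tri(propan-2-yl)silyloxy]chroman-4-ol (not isolated) | CC1(C)CC(O)c2cc(Br)c(O[Si](C(C)C)(C(C)C)C(C)C)cc2O1 | intermediate
11 | 6-bromo-2,2-dimethyl-7-[tri(propan-2-yl)silyloxy]-2H-chromene | CC1(C)C=Cc2cc(Br)c(O[Si](C(C)C)(C(C)C)C(C)C)cc2O1 | intermediate
12 | 2-{2,2-dimethyl-7-[tri(propan-2-yl)silyloxy]-2H-chromen-6-yl}-4,4,5,5-tetramethyl-1,3,2-dioxaborolane | CC1(C)C=Cc2cc(B3OC(C)(C)C(C)(C)O3)c(O[Si](C(C)C)(C(C)C)C(C)C)cc2O1 | intermediate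
13 | 1-(2,4,6-trihydroxyphenyl)ethan-1-one | CC(=O)c1c(O)cc(O)cc1O | starting material
14 | 1-(2,6-dihydroxy-4-{[2-(trimethylsilyl)ethoxy]methoxy}phenyl)ethan-1-one | CC(=O)c1c(O)cc(OCOCC[Si](C)(C)C)cc1O | intermediate
15 | (E)-1-(2,6-dihydroxy-4-{[2-(trimethylsilyl)ethoxy]methoxy}phenyl)-3-(dimethylamino)prop-2-en-1-one | CN(C)/C=C/C(=O)c1c(O)cc(OCOCC[Si](C)(C)C)cc1O | intermediate
16 | 5-hydroxy-3-iodo-7-{[2-(trimethylsilyl)ethoxy]methoxy}-4H-chromen-4-one | O=c1c(I)coc2cc(OCOCC[Si](C)(C)C)cc(O)c12 | intermediate
17 | 5-hydroxy-3,6-diiodo-7-{[2-(trimethylsilyl)ethoxy]methoxy}-4H-chromen-4-one | O=c1c(I)coc2cc(OCOCC[Si](C)(C)C)c(I)c(O)c12 | intermediate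
18 | 3-{2,2-dimethyl-7-[tri(propan-2-yl)silyloxy]-2H-chromen-6-yl}-5-hydroxy-6-iodo-7-{[2-(trimethylsilyl)ethoxy]methoxy}-4H-chromen-4-one | O=c1c(-c2cc3c(cc2O[Si](C(C)C)(C(C)C)C(C)C)OC(C)(C)C=C3)coc2cc(OCOCC[Si](C)(C)C)c(I)c(O)c12 | intermediate
19 | 2-methylbut-3-en-2-ol | C=CC(C)(C)O | starting material
20 | 9-{3-[(9-borabicyclo[3.3.1]nonan-9-yl)oxy]-3-methylbutyl}-9-borabicyclo[3.3.1]nonane (not isolated) | CC(C)(CCB1C2CCCC1CCC2)OB1C2CCCC1CCC2 | intermediate
21 | 3-{2,2-dimethyl-7-[tri(propan-2-yl)silyloxy]-2H-chromen-6-yl}-5-hydroxy-6-(3-hydroxy-3-methylbutyl)-7-{[2-(trimethylsilyl)ethoxy]methoxy}-4H-chromen-4-one | CC(C)(O)CCc1c(OCOCC[Si](C)(C)C)cc2occ(-c3cc4c(cc3O[Si](C(C)C)(C(C)C)C(C)C)OC(C)(C)C=C4)c(=O)c2c1O | intermediate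
22 | 5-hydroxy-6-(3-hydroxy-3-methylbutyl)-3-(7-hydroxy-2,2-dimethyl-2H-chromen-6-yl)-7-{[2-(trimethylsilyl)ethoxy]methoxy}-4H-chromen-4-one (not isolated) | CC(C)(O)CCc1c(OCOCC[Si](C)(C)C)cc2occ(-c3cc4c(cc3O)OC(C)(C)C=C4)c(=O)c2c1O | intermediate
23 | 5,7-dihydroxy-6-(3-hydroxy-3-methylbutyl)-3-(7-hydroxy-2,2-dimethyl-2H-chromen-6-yl)-4H-chromen-4-one | CC(C)(O)CCc1c(O)cc2occ(-c3cc4c(cc3O)OC(C)(C)C=C4)c(=O)c2c1O | target

## Step count and risks

Total step count: 13. Longest linear sequence: 9 steps (steps 1–6, then 11–13, from resorcinol monobenzoate); the chromone branch (steps 7–10) joins at step 11.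

Steps most likely to fail:

1. Step 5 (proposed new method). The oxocarbenium ion may lose a proton to the enol silane, or be captured by a second arene, faster than it forms the C–C bond. The sequence may also stall at the aldehyde stage, where loss of the phenol by retro-oxa-Michael fragmentation competes with ring closure, and the acid may oligomerise the chromene once it has formed. The fallback uses the established propargyl ether route, which builds the same ring through a different bond set. It sets out from 2. O-Alkylation with 3-chloro-3-methylbut-1-yne (DBU, CuCl2 0.1 mol %, MeCN, 0 °C) should give 2-bromo-5-[(2-methylbut-3-yn-2-yl)oxy]phenyl benzoate F1. Heating (N,N-diethylaniline, 190 °C) should effect propargyl Claisen rearrangement, 1,5-hydrogen shift and oxa-6π electrocyclisation at the less hindered ortho carbon, giving 6-bromo-2,2-dimethyl-2H-chromen-7-yl benzoate F2. Methanolysis (K2CO3, MeOH) should give 6-bromo-2,2-dimethyl-2H-chromen-7-ol F3, and silylation (TIPSCl, imidazole, DMF) returns to the route at 11.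

2. Step 11. Site selectivity between the two carbon–iodine bonds may erode, leading to double arylation, and slow transmetalation of the hindered ortho-silyloxy boronate may allow protodeiodination or protodeboronation. The fallback differentiates the halogens and reverses the order of the two couplings. It sets out from 15. N-Chlorosuccinimide (CH2Cl2, rt) should give 3-chloro-5-hydroxy-7-{[2-(trimethylsilyl)ethoxy]methoxy}-4H-chromen-4-one F4. Iodination as in step 10 should give 3-chloro-5-hydroxy-6-iodo-7-{[2-(trimethylsilyl)ethoxy]methoxy}-4H-chromen-4-one F5. B-Alkyl Suzuki coupling with alkylborane 20 (Pd(dppf)Cl2, K3PO4, DMF–H2O, 60 °C), in which the C–I bond reacts far ahead of the C–Cl bond, should give 3-chloro-5-hydroxy-6-(3-hydroxy-3-methylbutyl)-7-{[2-(trimethylsilyl)ethoxy]methoxy}-4H-chromen-4-one F6. Suzuki coupling of the activated alkenyl chloride with 12 (Pd(OAc)2, XPhos, K3PO4, dioxane–H2O, 80 °C) comes back to the route at 21.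

3. Step 12. Oxidative addition at the hindered, electron-rich C6–I bond next to a phenoxide may be slow, so that protodeiodination and beta-hydride elimination of the alkylpalladium intermediate compete. The fallback replaces the in-situ borane, which needs aqueous base, by a preformed organozinc reagent that transmetalates at room temperature without base. 4-Bromo-2-methylbutan-2-ol is silylated (Me3SiCl, imidazole, CH2Cl2) to (4-bromo-2-methylbutan-2-yloxy)trimethylsilane F7, and zinc insertion (Zn, LiCl, THF) gives bromo[3-methyl-3-(trimethylsilyloxy)butyl]zinc F8. The fallback sets out from 18: Negishi coupling with F8 (3 equiv, one being consumed by the 5-hydroxyl; Pd(OAc)2, CPhos, THF, rt) should give the trimethylsilyl ether of 21 F9. Its tertiary silyl ether is hydrolysed during an aqueous citric acid work-up, which comes back to the route at 21.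

## Further compounds

F1 | step 5 | 2-bromo-5-[(2-methylbut-3-yn-2-yl)oxy]phenyl benzoate | C#CC(C)(C)Oc1ccc(Br)c(OC(=O)c2ccccc2)c1
F2 | step 5 | 6-bromo-2,2-dimethyl-2H-chromen-7-yl benzoate | CC1(C)C=Cc2cc(Br)c(OC(=O)c3ccccc3)cc2O1
F3 | step 5 | 6-bromo-2,2-dimethyl-2H-chromen-7-ol | CC1(C)C=Cc2cc(Br)c(O)cc2O1
F4 | step 11 | 3-chloro-5-hydroxy-7-{[2-(trimethylsilyl)ethoxy]methoxy}-4H-chromen-4-one | O=c1c(Cl)coc2cc(OCOCC[Si](C)(C)C)cc(O)c12
F5 | step 11 | 3-chloro-5-hydroxy-6-iodo-7-{[2-(trimethylsilyl)ethoxy]methoxy}-4H-chromen-4-one | O=c1c(Cl)coc2cc(OCOCC[Si](C)(C)C)c(I)c(O)c12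
F6 | step 11 | 3-chloro-5-hydroxy-6-(3-hydroxy-3-methylbutyl)-7-{[2-(trimethylsilyl)ethoxy]methoxy}-4H-chromen-4-one | CC(C)(O)CCc1c(OCOCC[Si](C)(C)C)cc2occ(Cl)c(=O)c2c1O
F7 | step 12 | (4-bromo-2-methylbutan-2-yloxy)trimethylsilane | CC(C)(CCBr)O[Si](C)(C)C
F8 | step 12 | bromo[3-methyl-3-(trimethylsilyloxy)butyl]zinc | CC(C)(CC[Zn]Br)O[Si](C)(C)C
F9 | step 12 | 3-{2,2-dimethyl-7-[tri(propan-2-yl)silyloxy]-2H-chromen-6-yl}-5-hydroxy-6-[3-methyl-3-(trimethylsilyloxy)butyl]-7-{[2-(trimethylsilyl)ethoxy]methoxy}-4H-chromen-4-one | CC(C)(CCc1c(OCOCC[Si](C)(C)C)cc2occ(-c3cc4c(cc3O[Si](C(C)C)(C(C)C)C(C)C)OC(C)(C)C=C4)c(=O)c2c1O)O[Si](C)(C)C
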